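**Assumption:** positions carry germacrane numbers (ring C1–C10, C14 on C10, C15 on C4, C11–C13 on C7), so the SMILES reads as the (1R,3S,4S,6R,7S,8R,10R) 1β,10α-epoxy-3β,4α-dihydroxy-8β-angeloyloxy-6α,12-olide; the same numbers are used for the six-membered precursors. TBS = tert-butyldimethylsilyl, Bn = benzyl.

## Retrosynthetic overview

1. Argophyllin A ⇐ epoxidation of the 1(10)E-alkene; the angelate and the exocyclic methylene are put on an 8β-hydroxy-6α,12-lactone.
2. γ-Lactone and O-8 ⇐ ten-membered 6-ketone carrying an 8β-silyl group (masked hydroxyl) and a C7 acetate arm (glyoxylate aldol–elimination, then two hydride steps).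
3. Ten-membered ring ⇐ anionic oxy-Cope [3,3] shift of a trans-1-(2-silylvinyl)-2-isopropenylcyclohexanol: C8–C9 formed, C1–C6 broken, 1(10)E geometry and C8 set in the chair transition state.
4. Cyclohexanone with the C3/C4 trans-diol ⇐ (S)-carvone (Wharton transposition to trans-carveol, allylic oxidation, conjugate borylation–oxidation).
5. Ring order: six-membered ring (bought) → ten-membered carbocycle → γ-lactone → epoxide.

## Route

Step 1
Reactants: 1 (S)-(+)-carvone
Product: 2 (1S,4S,6S)-carvone 2,3-epoxide (epoxide trans to isopropenyl)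
Conditions: 30% H2O2, NaOH (aq), MeOH, 0 °C
Reagents that add atoms: hydrogen peroxide, OO
Why: Weitz–Scheffer nucleophilic epoxidation of the enone, with hydroperoxide entering the ring face opposite the isopropenyl group, which fixes the future C3–O bond.

Step 2
Reactants: 2 (1S,4S,6S)-carvone 2,3-epoxide
Product: 4 (1S,5R)-(−)-trans-carveol, via epoxy hydrazone 3 (not isolated)
Conditions: N2H4·H2O, AcOH (cat.), MeOH, 0 °C → rt
Reagents that add atoms: none
Why: Wharton transposition: the epoxy hydrazone loses N2 to give the allylic alcohol, and the retained epoxide C–O bond leaves the hydroxyl (future 3β-OH) trans to the isopropenyl group.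

Step 3
Reactants: 4 (1S,5R)-trans-carveol
Product: 5 (1S,5R)-trans-carveol TBS ether
Conditions: TBSCl, imidazole, DMF, rt
Reagents that add atoms: tert-butyldimethylsilyl chloride, CC(C)(C)[Si](C)(C)Cl
Why: Silyl ether formation protects the allylic hydroxyl for the oxidation that follows; no stereocentre is touched.

Step 4
Reactants: 5 (1S,5R)-trans-carveol TBS ether
Product: 6 (4S,6R)-4-(TBS-oxy)-3-methyl-6-(prop-1-en-2-yl)cyclohex-2-en-1-one
Conditions: CrO3, 3,5-dimethylpyrazole, CH2Cl2, −20 °C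
Reagents that add atoms: chromium trioxide, O=[Cr](=O)=O
Why: Chromium-based allylic oxidation of the ring methylene next to the trisubstituted alkene gives the conjugated enone, placing the ketone (future C6) beside the isopropenyl-bearing carbon without touching the stereocentres.

Step 5
Reactants: 6 (4S,6R)-enone
Product: 8 (2R,4S,5S)-4-(TBS-oxy)-5-hydroxy-5-methyl-2-(prop-1-en-2-yl)cyclohexan-1-one, via boryl ketone 7 (not isolated)
Conditions: CuCl (5 mol%), 1,3-dimesitylimidazolium chloride (5 mol%), NaOt-Bu (10 mol%), B2pin2, MeOH, THF, rt; then 30% H2O2, pH 7 buffer, 0 °C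
Reagents that add atoms: hydrogen peroxide, OO (bis(pinacolato)diboron, CC1(C)OB(OC1(C)C)B1OC(C)(C)C(C)(C)O1, supplies the boryl group carried only by 7)
Why: Copper-catalysed conjugate borylation puts boron on the β-carbon anti to the neighbouring silyloxy group, and C–B oxidation with retention gives the tertiary alcohol trans to the C3 oxygen (the 3β,4α-diol pattern).

Step 6
Reactants: 8 (2R,4S,5S)-hydroxy ketone
Product: 9 (2R,4S,5S)-4,5-bis(TBS-oxy)-5-methyl-2-(prop-1-en-2-yl)cyclohexan-1-one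
Conditions: TBSOTf, 2,6-lutidine, CH2Cl2, −78 → 0 °C
Reagents that add atoms: tert-butyldimethylsilyl triflate, CC(C)(C)[Si](C)(C)OS(=O)(=O)C(F)(F)F
Why: Silylation of the tertiary alcohol blocks retro-aldol and elimination in the basic steps ahead; no stereocentre changes.

Step 7
Reactants: 10 (E)-1,2-bis(tributylstannyl)ethene
Product: 12 (E)-benzyl(dimethyl)[2-(tributylstannyl)ethenyl]silane, via stannylvinyllithium 11 (not isolated)
Conditions: n-BuLi (1 equiv), THF, −78 °C; then BnMe2SiCl, −78 °C → rt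
Reagents that add atoms: benzylchlorodimethylsilane, C[Si](C)(Cl)Cc1ccccc1
Why: Tin–lithium exchange at one terminus and silylation of the vinyllithium proceed with retention of the E geometry.

Step 8
Reactants: 9 (2R,4S,5S)-bis(TBS-oxy) ketone; 12 (E)-silyl stannane
Product: 14 (1R,2R,4S,5S)-1-[(E)-2-(benzyldimethylsilyl)ethenyl]-4,5-bis(TBS-oxy)-5-methyl-2-(prop-1-en-2-yl)cyclohexan-1-ol, via silylvinyllithium 13 (not isolated)
Conditions: 12, MeLi, THF, −78 °C; CeCl3, −78 °C; then 9, −78 °C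
Reagents that add atoms: none
Why: Organocerium 1,2-addition (after tin–lithium exchange) enters equatorially, away from the axial 4-silyloxy group and trans to the isopropenyl group, giving the trans-1,2-dialkenyl carbinol needed for a chair [3,3] transition state.

Step 9
Reactants: 14 (1R,2R,4S,5S)-dialkenyl carbinol
Product: 17 ethyl (E)-2-[ten-membered 6-oxo ring-7-ylidene]acetate (1(10)E; 8β-SiMe2Bn; 3β,4α-bis-OTBS), via potassium enolate 15 (not isolated), via aldol mesylate 16 (not isolated)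
Conditions: KN(SiMe3)2, 18-crown-6, THF, 0 °C → rt; −78 °C, ethyl glyoxylate; then MsCl, Et3N, −78 → 0 °C
Reagents that add atoms: ethyl glyoxylate, CCOC(=O)C=O (methanesulfonyl chloride, CS(=O)(=O)Cl, is carried only by 16)
Why: Anionic oxy-Cope rearrangement through a chair transition state breaks C1–C6 and forms C8–C9, giving the ten-membered enolate with the 1(10)E-alkene and the silyl group equatorial at C8 (8β, chirality transfer), after which aldol addition to the glyoxylate and E1cB loss of mesylate attach C11–C12 as an alkylidene.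

Step 10
Reactants: 17 alkylidene keto ester
Product: 19 ethyl (1(10)E)-8β-(benzyldimethylsilyl)-3β,4α-bis(TBS-oxy)-6-oxo-13-norgermacr-1(10)-en-12-oate (7α-H), via lithium enolate 18 (not isolated)
Conditions: LiBH(s-Bu)3, THF, −78 °C; then AcOH, −78 °C
Reagents that add atoms: none
Why: Conjugate (1,4) hydride addition at C11 gives the C6 enolate, which is protonated at C7 from the exposed peripheral face of the medium ring (anti to the C8–C9 bond), placing H-7 α and the acetate arm β, cis to the 8β-silyl group.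

Step 11
Reactants: 19 keto ester
Product: 21 (1(10)E)-8β-(benzyldimethylsilyl)-3β,4α-bis(TBS-oxy)-13-norgermacr-1(10)-en-6α,12-olide, via hydroxy ester 20 (not isolated)
Conditions: NaBH4, EtOH, −20 °C; then PPTS, benzene, 50 °C
Reagents that add atoms: none
Why: Hydride adds to the C6 carbonyl from the same peripheral face (macrocyclic stereocontrol) to give the 6α-alcohol, and acid-catalysed lactonisation closes the trans γ-lactone, O-8 still being masked as silicon so that only the 6,12-lactone can form.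

Step 12
Reactants: 21 silyl lactone
Product: 23 (1(10)E)-8β-hydroxy-3β,4α-bis(TBS-oxy)-13-norgermacr-1(10)-en-6α,12-olide, via silanol 22 (not isolated)
Conditions: Bu4NF, THF, 0 °C, 15 min; then KHCO3, 30% H2O2, MeOH/THF, rt
Reagents that add atoms: hydrogen peroxide, OO
Why: Tamao–Fleming oxidation: fluoride removes the benzyl group from silicon and peroxide then moves C8 from silicon to oxygen with retention, unveiling the 8β-hydroxyl.

Step 13
Reactants: 23 hydroxy lactone
Product: 26 (1(10)E)-8β-hydroxy-3β,4α-bis(TBS-oxy)germacra-1(10),11(13)-dien-6α,12-olide, via Mannich base 24 (not isolated), via methiodide 25 (not isolated)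
Conditions: LiN(i-Pr)2 (2.5 equiv), THF, −78 °C; CH2=NMe2+ I−, −78 °C → rt; then MeI, MeOH; NaHCO3 (aq), CH2Cl2
Reagents that add atoms: N,N-dimethylmethyleneiminium iodide, C=[N+](C)C.[I-]
Why: Mannich reaction of the lactone enolate with the iminium salt, then quaternisation and Hofmann-type elimination, installs the exocyclic methylene; no stereocentre is formed.

Step 14
Reactants: 26 α-methylene hydroxy lactone
Product: 27 (1(10)E)-8β-angeloyloxy-3β,4α-bis(TBS-oxy)germacra-1(10),11(13)-dien-6α,12-olide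
Conditions: angelic acid, 2,4,6-trichlorobenzoyl chloride, Et3N, toluene, rt; then 26, 80 °C
Reagents that add atoms: angelic acid, C/C=C(/C)C(=O)O
Why: Yamaguchi esterification through the mixed anhydride without DMAP acylates the 8β-hydroxyl with retention at C8 and keeps the Z geometry of the angelate.

Step 15
Reactants: 27 bis-silyl angelate
Product: 28 (1(10)E)-8β-angeloyloxy-3β,4α-dihydroxygermacra-1(10),11(13)-dien-6α,12-olide
Conditions: HF·pyridine, pyridine, THF, 0 °C → rt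
Reagents that add atoms: none
Why: Fluoride cleavage of both silyl ethers leaves ester, lactone and alkenes untouched and changes no stereocentre.

Step 16
Reactants: 28 diol
Product: 29 argophyllin A
Conditions: mCPBA, NaHCO3, CH2Cl2, 0 °C
Reagents that add atoms: 3-chloroperbenzoic acid, OOC(=O)c1cccc(Cl)c1
Why: Prilezhaev epoxidation picks the only electron-rich alkene and attacks the exposed face of the E-cyclodecene (assisted by hydrogen bonding to the homoallylic 3β-hydroxyl), giving the 1β,10α-epoxide.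

## Compound list

1 | (S)-(+)-carvone | O=C1C(C)=CC[C@H](C(C)=C)C1 | starting material
2 | (1S,4S,6S)-1-methyl-4-(prop-1-en-2-yl)-7-oxabicyclo[4.1.0]heptan-2-one | O=C1[C@@]2(C)O[C@H]2C[C@H](C(C)=C)C1 | intermediate
3 | hydrazone of 2 | NN=C1[C@@]2(C)O[C@H]2C[C@H](C(C)=C)C1 | intermediate (not isolated)
4 | (1S,5R)-trans-carveol | C1C=C(C)[C@@H](O)C[C@@H]1C(C)=C | intermediate
5 | (1S,5R)-trans-carveol TBS ether | C1C=C(C)[C@@H](O[Si](C)(C)C(C)(C)C)C[C@@H]1C(C)=C | intermediate
6 | (4S,6R)-4-(TBS-oxy)-3-methyl-6-(prop-1-en-2-yl)cyclohex-2-en-1-one | O=C1C=C(C)[C@@H](O[Si](C)(C)C(C)(C)C)C[C@@H]1C(C)=C | intermediate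
7 | β-boryl ketone (Bpin on the methyl-bearing carbon, trans to OTBS) | O=C1C[C@](C)(B2OC(C)(C)C(C)(C)O2)[C@@H](O[Si](C)(C)C(C)(C)C)C[C@@H]1C(C)=C | intermediate (not isolated)
8 | (2R,4S,5S)-4-(TBS-oxy)-5-hydroxy-5-methyl-2-(prop-1-en-2-yl)cyclohexan-1-one | O=C1C[C@](C)(O)[C@@H](O[Si](C)(C)C(C)(C)C)C[C@@H]1C(C)=C | intermediate
9 | (2R,4S,5S)-4,5-bis(TBS-oxy)-5-methyl-2-(prop-1-en-2-yl)cyclohexan-1-one | O=C1C[C@](C)(O[Si](C)(C)C(C)(C)C)[C@@H](O[Si](C)(C)C(C)(C)C)C[C@@H]1C(C)=C | intermediate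
10 | (E)-1,2-bis(tributylstannyl)ethene | CCCC[Sn](CCCC)(CCCC)/C=C/[Sn](CCCC)(CCCC)CCCC | starting material
11 | (E)-2-(tributylstannyl)ethenyllithium | [Li]/C=C/[Sn](CCCC)(CCCC)CCCC | intermediate (not isolated)
12 | (E)-benzyl(dimethyl)[2-(tributylstannyl)ethenyl]silane | CCCC[Sn](CCCC)(CCCC)/C=C/[Si](C)(C)Cc1ccccc1 | intermediate
13 | (E)-2-[benzyl(dimethyl)silyl]ethenyllithium | [Li]/C=C/[Si](C)(C)Cc1ccccc1 | intermediate (not isolated)
14 | (1R,2R,4S,5S)-1-[(E)-2-(benzyldimethylsilyl)ethenyl]-4,5-bis(TBS-oxy)-5-methyl-2-(prop-1-en-2-yl)cyclohexan-1-ol | O[C@]1(/C=C/[Si](C)(C)Cc2ccccc2)C[C@](C)(O[Si](C)(C)C(C)(C)C)[C@@H](O[Si](C)(C)C(C)(C)C)C[C@@H]1C(C)=C | intermediate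
15 | potassium enolate of the ring-expanded ketone (C6–OK, C6=C7; 1(10)E; 8β-SiMe2Bn) | [K+].[O-]/C1=C\[C@H]([Si](C)(C)Cc2ccccc2)C/C(C)=C/C[C@H](O[Si](C)(C)C(C)(C)C)[C@@](C)(O[Si](C)(C)C(C)(C)C)C1 | intermediate (not isolated)
16 | aldol mesylate (C7 and C11 epimer mixture) | O=C1C[C@](C)(O[Si](C)(C)C(C)(C)C)[C@@H](O[Si](C)(C)C(C)(C)C)C/C=C(C)/C[C@@H]([Si](C)(C)Cc2ccccc2)C1C(OS(C)(=O)=O)C(=O)OCC | intermediate (not isolated)
17 | ethyl (E)-alkylidene keto ester (6-oxo; C7=C11; 1(10)E; 8β-SiMe2Bn; 3β,4α-bis-OTBS) | O=C1C[C@](C)(O[Si](C)(C)C(C)(C)C)[C@@H](O[Si](C)(C)C(C)(C)C)C/C=C(C)/C[C@@H]([Si](C)(C)Cc2ccccc2)/C1=C/C(=O)OCC | intermediate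
18 | lithium enolate from conjugate reduction (C6–OLi, C6=C7) | [Li+].[O-]C1=C(CC(=O)OCC)[C@H]([Si](C)(C)Cc2ccccc2)C/C(C)=C/C[C@H](O[Si](C)(C)C(C)(C)C)[C@@](C)(O[Si](C)(C)C(C)(C)C)C1 | intermediate (not isolated)
19 | ethyl (1(10)E)-8β-(benzyldimethylsilyl)-3β,4α-bis(TBS-oxy)-6-oxo-13-norgermacr-1(10)-en-12-oate (7α-H) | O=C1C[C@](C)(O[Si](C)(C)C(C)(C)C)[C@@H](O[Si](C)(C)C(C)(C)C)C/C=C(C)/C[C@@H]([Si](C)(C)Cc2ccccc2)[C@H]1CC(=O)OCC | intermediate
20 | 6α-hydroxy ester from 19 | O[C@@H]1C[C@](C)(O[Si](C)(C)C(C)(C)C)[C@@H](O[Si](C)(C)C(C)(C)C)C/C=C(C)/C[C@@H]([Si](C)(C)Cc2ccccc2)[C@H]1CC(=O)OCC | intermediate (not isolated)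
21 | (1(10)E)-8β-(benzyldimethylsilyl)-3β,4α-bis(TBS-oxy)-13-norgermacr-1(10)-en-6α,12-olide | C1C(=O)O[C@@H]2C[C@](C)(O[Si](C)(C)C(C)(C)C)[C@@H](O[Si](C)(C)C(C)(C)C)C/C=C(C)/C[C@@H]([Si](C)(C)Cc3ccccc3)[C@@H]12 | intermediate
22 | 8β-(hydroxydimethylsilyl) lactone (silanol) | C1C(=O)O[C@@H]2C[C@](C)(O[Si](C)(C)C(C)(C)C)[C@@H](O[Si](C)(C)C(C)(C)C)C/C=C(C)/C[C@@H]([Si](C)(C)O)[C@@H]12 | intermediate (not isolated)
23 | (1(10)E)-8β-hydroxy-3β,4α-bis(TBS-oxy)-13-norgermacr-1(10)-en-6α,12-olide | C1C(=O)O[C@@H]2C[C@](C)(O[Si](C)(C)C(C)(C)C)[C@@H](O[Si](C)(C)C(C)(C)C)C/C=C(C)/C[C@@H](O)[C@@H]12 | intermediate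
24 | 11-(dimethylaminomethyl) lactone (Mannich base, C11 epimers) | CN(C)CC1C(=O)O[C@@H]2C[C@](C)(O[Si](C)(C)C(C)(C)C)[C@@H](O[Si](C)(C)C(C)(C)C)C/C=C(C)/C[C@@H](O)[C@@H]12 | intermediate (not isolated)
25 | methiodide of 24 | C[N+](C)(C)CC1C(=O)O[C@@H]2C[C@](C)(O[Si](C)(C)C(C)(C)C)[C@@H](O[Si](C)(C)C(C)(C)C)C/C=C(C)/C[C@@H](O)[C@@H]12.[I-] | intermediate (not isolated)
26 | (1(10)E)-8β-hydroxy-3β,4α-bis(TBS-oxy)germacra-1(10),11(13)-dien-6α,12-olide | C=C1C(=O)O[C@@H]2C[C@](C)(O[Si](C)(C)C(C)(C)C)[C@@H](O[Si](C)(C)C(C)(C)C)C/C=C(C)/C[C@@H](O)[C@@H]12 | intermediate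
27 | (1(10)E)-8β-angeloyloxy-3β,4α-bis(TBS-oxy)germacra-1(10),11(13)-dien-6α,12-olide | C=C1C(=O)O[C@@H]2C[C@](C)(O[Si](C)(C)C(C)(C)C)[C@@H](O[Si](C)(C)C(C)(C)C)C/C=C(C)/C[C@@H](OC(=O)/C(C)=C\C)[C@@H]12 | intermediate
28 | (1(10)E)-8β-angeloyloxy-3β,4α-dihydroxygermacra-1(10),11(13)-dien-6α,12-olide | C=C1C(=O)O[C@@H]2C[C@](C)(O)[C@@H](O)C/C=C(C)/C[C@@H](OC(=O)/C(C)=C\C)[C@@H]12 | intermediate
29 | argophyllin A | C=C1C(=O)O[C@@H]2C[C@](C)(O)[C@@H](O)C[C@H]3O[C@]3(C)C[C@@H](OC(=O)/C(C)=C\C)[C@@H]12 | target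

## Step count and risks

Total step count: 16. Longest linear sequence: 15 (steps 1–6 and 8–16; step 7 makes the two-carbon fragment).

**Step 9 (rearrangement–aldol–elimination cascade).** The basic medium may cause silyl migration, enolate equilibration with loss of the β-silyloxy group, or a non-chair pathway. The fallback sets out from 14 and comes back at 17. Compound 14 is silylated (Me3SiCl, imidazole) to its trimethylsilyl ether F1. The [3,3] shift is then run without base as a neutral siloxy-Cope rearrangement (o-dichlorobenzene, 200 °C) to the ring-expanded trimethylsilyl enol ether F2. A Mukaiyama aldol with ethyl glyoxylate (BF3·OEt2, −78 °C) gives the β-hydroxy ester F3, which is dehydrated (MsCl, Et3N) to 17.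

**Step 10 (C7 configuration by protonation).** If enolate 18 is protonated on the unexpected face, C7 comes out epimeric. The fallback sets out from 14 and comes back at 19. The KN(SiMe3)2/18-crown-6 rearrangement is repeated and enolate 15 is quenched with ethyl bromoacetate, so that a carbon electrophile instead of a proton enters C7. Attack on a given face then gives the C7 configuration opposite to that from protonation on that face. No compound outside the list is made (F0).

**Step 11 (C6 configuration by undirected hydride addition).** Peripheral attack may not dominate and the 6β-alcohol (cis-lactone) could form. The fallback sets out from 19 and comes back at 23. O-8 is unmasked first (Bu4NF, then KHCO3/H2O2) to give the 8β-hydroxy ketone F4. Me4NBH(OAc)3 (AcOH/MeCN, −20 °C) then delivers hydride internally from the boron bound to O-8 and gives the anti-1,3-diol F5 with the 6α-hydroxyl. PPTS closes the trans 6α,12-lactone, the cis-fused 8β,12-lactone being the disfavoured ring, which gives 23 directly.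

## Further compounds

F1 | step 9 | trimethylsilyl ether of 14 | C[Si](C)(C)O[C@]1(/C=C/[Si](C)(C)Cc2ccccc2)C[C@](C)(O[Si](C)(C)C(C)(C)C)[C@@H](O[Si](C)(C)C(C)(C)C)C[C@@H]1C(C)=C
F2 | step 9 | ring-expanded trimethylsilyl enol ether (C6–OSiMe3, C6=C7; 1(10)E; 8β-SiMe2Bn) | C[Si](C)(C)O/C1=C\[C@H]([Si](C)(C)Cc2ccccc2)C/C(C)=C/C[C@H](O[Si](C)(C)C(C)(C)C)[C@@](C)(O[Si](C)(C)C(C)(C)C)C1
F3 | step 9 | aldol adduct of the ring-expanded ketone with ethyl glyoxylate (C7 and C11 epimers) | O=C1C[C@](C)(O[Si](C)(C)C(C)(C)C)[C@@H](O[Si](C)(C)C(C)(C)C)C/C=C(C)/C[C@@H]([Si](C)(C)Cc2ccccc2)C1C(O)C(=O)OCC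
F0 | step 10 | none | none
F4 | step 11 | ethyl (1(10)E)-8β-hydroxy-3β,4α-bis(TBS-oxy)-6-oxo-13-norgermacr-1(10)-en-12-oate | O=C1C[C@](C)(O[Si](C)(C)C(C)(C)C)[C@@H](O[Si](C)(C)C(C)(C)C)C/C=C(C)/C[C@@H](O)[C@H]1CC(=O)OCC
F5 | step 11 | ethyl (1(10)E)-6α,8β-dihydroxy-3β,4α-bis(TBS-oxy)-13-norgermacr-1(10)-en-12-oate | O[C@@H]1C[C@](C)(O[Si](C)(C)C(C)(C)C)[C@@H](O[Si](C)(C)C(C)(C)C)C/C=C(C)/C[C@@H](O)[C@H]1CC(=O)OCC
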